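The data were generated by integration with constants of no real substance; noise was put on by code.

Substrate plus product holds at the charge once the portions are in: the birch run shows 100% at 30.0 h. So the substrate left tells us the product too.

all flasks: substrate 20 mM (in portions, 4); added ligand 3.3 µM

| run | enzyme | remark | time |
|---|---|---|---|
| larch | 1.3 µM | run made earlier; portions every 1.5 h |  |
| birch | 3 µM | run made earlier; portions every 1.5 h |  |
| flask | 2.0 µM | the portions of substrate follow each other after 1.5 h, the first at the start | 40 h |

| run | time / h | product / % | substrate / % |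
|---|---|---|---|
| larch | 8.00 | 8.4 | 92.5 |
| larch | 15.0 | 16.8 | 83.4 |
| larch | 25.0 | 27.8 | 72.0 |
| larch | 30.0 | 32.6 | 66.6 |
| birch | 4.00 | 9.2 | 65.4 |
| birch | 12.0 | 31.8 | 68.2 |
| birch | 20.0 | 50.9 | 48.1 |
| birch | 30.0 | 69.0 | 31.0 |

(scatter of a reading: 0.5 percentage points)

* concentration of product at 40 h, in mM
* concentration of substrate at 40 h, in mM



We treat the portions as one charge at their mean time, 2.25 h, and read a first-order constant k in substrate from the last substrate reading of each run: 0.0146 h⁻¹ for larch, 0.0422 h⁻¹ for birch. Enzyme differs by a factor 2.31 between them, but k by 2.89.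

So we carry the enzyme exponent n, the power of the enzyme charge that k follows at this ligand charge: 1.27, as read from these readings. At 2.0 µM enzyme it gives k = 0.0253 h⁻¹, and by our reckoning 40 h leaves 7.71 mM of substrate, slightly below the forecast.

The forecast gives 12.2 mM of product and 7.8 mM of substrate, holding that “the rate is more than proportional to enzyme”.

The flask ends with 12.3 mM of product and 7.68 mM of substrate. The equations behind it:

enzyme + added ligand ⇌ idle complex, settled at all times (K = 3.29 × 10⁵ L mol⁻¹); substrate + enzyme → product + enzyme, rate k2*[substrate]*[enzyme]/(1 + ([substrate]/Km2) + ([product]/Kp2)) (8.42 mM, 21.1 mM, k = 63500 L mol⁻¹ h⁻¹) At 40.0 h idle complex holds 44.3% of the catalyst charged in the flask and 48.9% in the neighbour flask charged with 0.800 µM of enzyme, a larger share at the smaller charge. Put n to that neighbour: k becomes 0.00792 h⁻¹, which leaves 14.8 mM of substrate, and the neighbour flask holds 14.6 mM of substrate.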